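The side chain is cut between the benzylic CH2 and the CH2 next to the tertiary carbinol. The benzylic carbon sits on C3′ of ring A, between the oxygen-bearing C2′ and C4′, so it is the methyl group of 2-methylresorcinol. The carbinol carbon, its oxygen and the neighbouring CH2 form a 2,2-disubstituted epoxide, available in one catalytic asymmetric step from 6-methylhept-5-en-2-one. In one operation a benzylic carbanion of the bis-MOM arene opens the (R)-epoxide at its CH2, forming the C–C bond and unveiling the tertiary alcohol with its configuration untouched. The chalcone is then added by ortho-lithiation and acylation with a cinnamoyl Weinreb amide.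

Key step: step 3

Assumption: the (R)-BINOL-derived La/Li catalyst is taken to deliver the (R)-epoxide in step 1; if the sense of induction is the opposite, the (S)-BINOL complex is used and nothing else changes.

Step 1
Reactants: 1 6-methylhept-5-en-2-one
Product: 2 (R)-2-methyl-2-(4-methylpent-3-en-1-yl)oxirane
Conditions: Me3S(O)I, NaH, THF; then La-Li3-tris[(R)-binaphthoxide] (5 mol %), (2,4,6-(MeO)3C6H2)3P=O (5 mol %), 5 Å MS, THF, rt
Reagents that add atoms: trimethylsulfoxonium iodide, C[S+](C)(C)=O.[I-]
Why: Catalytic asymmetric Corey–Chaykovsky epoxidation, in which the heterobimetallic La/Li/BINOLate complex binds the methyl ketone and the sulfoxonium ylide together, so that CH2 should be delivered to one enantiotopic carbonyl face (methyl versus homoprenyl) and set the quaternary (R) centre, while the unactivated trisubstituted alkene is inert to the ylide.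

Step 2
Reactants: 3 2-methylresorcinol
Product: 4 1,3-bis(methoxymethoxy)-2-methylbenzene
Conditions: NaH, MOMCl, DMF, 0 °C → rt
Reagents that add atoms: chloromethyl methyl ether (MOMCl), COCCl
Why: Williamson O-alkylation of the bis-phenoxide; the MOM acetals tolerate the organoalkali steps that follow and later direct ortho-lithiation.

Step 3
Reactants: 4 1,3-bis(methoxymethoxy)-2-methylbenzene; 2 (R)-2-methyl-2-(4-methylpent-3-en-1-yl)oxirane
Product: 6 (3R)-1-[2,6-bis(methoxymethoxy)phenyl]-3,7-dimethyloct-6-en-3-ol, via benzylic potassium reagent 5 (not isolated)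
Conditions: n-BuLi, KOt-Bu, TMP(H), THF, −78 °C; then 2, −78 °C → rt; aq. NH4Cl
Reagents that add atoms: none
Why: The mixed Li/K amide base should metalate the methyl group of 4 to give 5, because TMP(H) shuttles any aryl anion formed kinetically next to OMOM to the thermodynamically preferred benzylic site (benzylic metalation of alkoxytoluenes with mixed Li/K amide superbases). Carbanion 5 then opens epoxide 2 by SN2 attack at its CH2, which forms the ArCH2–CH2 bond and releases the tertiary alkoxide (epoxide opening by benzylic organoalkali reagents). No ring is closed and no stereocentre is created: the C–O bond at the quaternary carbon is never broken, so the (R) configuration of 2 is carried unchanged into C3 of 6. The step needs benzylic rather than ring metalation, which the equilibrating amide and the two flanking, cation-chelating OMOM groups secure, and attack at CH2 rather than at the quaternary epoxide carbon, which sterics secure. A two-electron opening is chosen because a radical on the CH2 next to the carbinol would be a 5-hexenyl radical and would cyclise onto the C6=C7 alkene.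

Step 4
Reactants: 7 4-(methoxymethoxy)benzaldehyde; 8 diethyl {2-[methoxy(methyl)amino]-2-oxoethyl}phosphonate
Product: 9 (2E)-N-methoxy-3-[4-(methoxymethoxy)phenyl]-N-methylprop-2-enamide
Conditions: NaH, THF, 0 °C → rt
Reagents that add atoms: none
Why: Horner–Wadsworth–Emmons olefination, in which the stabilised phosphonate anion adds reversibly and eliminates through the anti oxaphosphetane, so the (E)-enamide should dominate.

Step 5
Reactants: 6 (3R)-1-[2,6-bis(methoxymethoxy)phenyl]-3,7-dimethyloct-6-en-3-ol; 9 (2E)-N-methoxy-3-[4-(methoxymethoxy)phenyl]-N-methylprop-2-enamide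
Product: 11 (2E)-1-[3-[(3R)-3-hydroxy-3,7-dimethyloct-6-en-1-yl]-2,4-bis(methoxymethoxy)phenyl]-3-[4-(methoxymethoxy)phenyl]prop-2-en-1-one, via dilithiated aryl alkoxide 10 (not isolated)
Conditions: n-BuLi (2.2 equiv), TMEDA, THF, 0 °C; then 9, −78 → 0 °C; aq. NH4Cl
Reagents that add atoms: none
Why: Directed ortho-metalation followed by Weinreb ketone synthesis: after the first equivalent of base forms the alkoxide, OMOM directs lithiation to C4 (equivalent to C6, the only ring positions ortho to OMOM), and the aryllithium adds 1,2 to the amide to give a chelated tetrahedral adduct that releases the (E)-enone only on work-up.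

Step 6
Reactants: 11 (2E)-1-[3-[(3R)-3-hydroxy-3,7-dimethyloct-6-en-1-yl]-2,4-bis(methoxymethoxy)phenyl]-3-[4-(methoxymethoxy)phenyl]prop-2-en-1-one
Product: 13 (2E)-1-[2,4-dihydroxy-3-[(3R)-3-hydroxy-3,7-dimethyloct-6-en-1-yl]phenyl]-3-(4-hydroxyphenyl)prop-2-en-1-one (CNP0156752.1), via tetrakis(trimethylsilyl) ether 12 (not isolated)
Conditions: TMSOTf, 2,2′-bipyridyl, MeCN, 0 °C → rt; then H2O/THF, citric acid, rt
Reagents that add atoms: none
Why: Silyl triflate/2,2′-bipyridyl cleavage of aryl MOM ethers exchanges each ArO–CH2OMe for ArO–SiMe3 without free Brønsted acid while the tertiary hydroxyl is masked as its TMS ether, and mild aqueous hydrolysis should then free all four hydroxyls without ionising the tertiary carbinol or touching the enone and the alkene.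

Compound list
1 | 6-methylhept-5-en-2-one | CC(C)=CCCC(C)=O | starting material
2 | (R)-2-methyl-2-(4-methylpent-3-en-1-yl)oxirane | CC(C)=CCC[C@@]1(C)OC1 | intermediate
3 | 2-methylresorcinol (2-methylbenzene-1,3-diol) | Cc1c(O)cccc1O | starting material
4 | 1,3-bis(methoxymethoxy)-2-methylbenzene | Cc1c(OCOC)cccc1OCOC | intermediate
5 | [2,6-bis(methoxymethoxy)benzyl]potassium | [K]Cc1c(OCOC)cccc1OCOC | intermediate
6 | (3R)-1-[2,6-bis(methoxymethoxy)phenyl]-3,7-dimethyloct-6-en-3-ol | CC(C)=CCC[C@@](C)(O)CCc1c(OCOC)cccc1OCOC | intermediate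
7 | 4-(methoxymethoxy)benzaldehyde | COCOc1ccc(C=O)cc1 | starting material
8 | diethyl {2-[methoxy(methyl)amino]-2-oxoethyl}phosphonate | CCOP(=O)(OCC)CC(=O)N(C)OC | starting material
9 | (2E)-N-methoxy-3-[4-(methoxymethoxy)phenyl]-N-methylprop-2-enamide | COCOc1ccc(/C=C/C(=O)N(C)OC)cc1 | intermediate
10 | lithium (3R)-1-[3-lithio-2,6-bis(methoxymethoxy)phenyl]-3,7-dimethyloct-6-en-3-olate | CC(C)=CCC[C@@](C)(O[Li])CCc1c(OCOC)ccc([Li])c1OCOC | intermediate
11 | (2E)-1-[3-[(3R)-3-hydroxy-3,7-dimethyloct-6-en-1-yl]-2,4-bis(methoxymethoxy)phenyl]-3-[4-(methoxymethoxy)phenyl]prop-2-en-1-one | CC(C)=CCC[C@@](C)(O)CCc1c(OCOC)ccc(C(=O)/C=C/c2ccc(OCOC)cc2)c1OCOC | intermediate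
12 | (2E)-1-[3-[(3R)-3,7-dimethyl-3-(trimethylsilyloxy)oct-6-en-1-yl]-2,4-bis(trimethylsilyloxy)phenyl]-3-[4-(trimethylsilyloxy)phenyl]prop-2-en-1-one | CC(C)=CCC[C@@](C)(O[Si](C)(C)C)CCc1c(O[Si](C)(C)C)ccc(C(=O)/C=C/c2ccc(O[Si](C)(C)C)cc2)c1O[Si](C)(C)C | intermediate
13 | (2E)-1-[2,4-dihydroxy-3-[(3R)-3-hydroxy-3,7-dimethyloct-6-en-1-yl]phenyl]-3-(4-hydroxyphenyl)prop-2-en-1-one | CC(C)=CCC[C@@](C)(O)CCc1c(O)ccc(C(=O)/C=C/c2ccc(O)cc2)c1O | target

Total step count: 6. Longest linear sequence: 4 steps (steps 2, 3, 5, 6 from 2-methylresorcinol; equally steps 1, 3, 5, 6 from 6-methylhept-5-en-2-one).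

Steps most likely to fail

Step 3 (key step). Metalation may settle on a ring carbon next to OMOM instead of on the methyl group. The strongly basic carbanion/amide mixture may also abstract a proton from the epoxide, isomerising it to an allylic alkoxide, faster than it substitutes. The fallback sets out from epoxide 2 and returns at 6, using a much less basic benzylic Grignard reagent under copper catalysis. Resorcinol is converted (NaH, MOMCl, DMF) into 1,3-bis(methoxymethoxy)benzene F1. Lithiation between the two acetal oxygens (n-BuLi, THF, 0 °C) and trapping with paraformaldehyde should give [2,6-bis(methoxymethoxy)phenyl]methanol F2. Appel chlorination (PPh3, CCl4, CH2Cl2, rt; neutral, so the acetals are safe) should give 2-(chloromethyl)-1,3-bis(methoxymethoxy)benzene F3. Magnesium insertion (activated Mg, THF, 0 °C, slow addition to limit Wurtz coupling) gives [2,6-bis(methoxymethoxy)benzyl]magnesium chloride F4. With CuI (10 mol %) in THF at −30 → 0 °C this should open 2 at its CH2 and give 6.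

Step 6. The Lewis-acidic silyl triflate may ionise the tertiary C–O bond, leading to ring closure onto a neighbouring phenolic oxygen or onto the alkene, or may leave the hindered 2′-O-MOM group uncleaved. The fallback sets out from 11 and returns at 13, masking the carbinol before a conventional protic acetal cleavage. TBSOTf and 2,6-lutidine (CH2Cl2, −78 → 0 °C) should silylate only the tertiary hydroxyl, since the ketone cannot enolise, to give (2E)-1-[3-[(3R)-3-(tert-butyldimethylsilyloxy)-3,7-dimethyloct-6-en-1-yl]-2,4-bis(methoxymethoxy)phenyl]-3-[4-(methoxymethoxy)phenyl]prop-2-en-1-one F5. Methanolysis (1 M HCl, MeOH, 40 °C) should remove the three MOM groups while the shielded, weakly basic silyl ether oxygen resists protonation and ionisation, giving (2E)-1-[3-[(3R)-3-(tert-butyldimethylsilyloxy)-3,7-dimethyloct-6-en-1-yl]-2,4-dihydroxyphenyl]-3-(4-hydroxyphenyl)prop-2-en-1-one F6. Buffered HF·pyridine (pyridine, THF, 0 °C → rt) then frees the tertiary alcohol to give 13.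

Step 5. The aryllithium may add in conjugate fashion to the cinnamoyl amide, or residual butyllithium may consume the amide, so that the enone is formed inefficiently. The fallback sets out from 6 and returns at 11, building the enone by aldol condensation instead. The same aryllithium 10 is quenched with N-methoxy-N-methylacetamide, which should give 1-[3-[(3R)-3-hydroxy-3,7-dimethyloct-6-en-1-yl]-2,4-bis(methoxymethoxy)phenyl]ethan-1-one F7. Claisen–Schmidt condensation of this ketone with aldehyde 7 (KOH, EtOH, rt) should give 11.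

Further compounds
F1 | step 3 | 1,3-bis(methoxymethoxy)benzene | COCOc1cccc(OCOC)c1
F2 | step 3 | [2,6-bis(methoxymethoxy)phenyl]methanol | OCc1c(OCOC)cccc1OCOC
F3 | step 3 | 2-(chloromethyl)-1,3-bis(methoxymethoxy)benzene | ClCc1c(OCOC)cccc1OCOC
F4 | step 3 | [2,6-bis(methoxymethoxy)benzyl]magnesium chloride | Cl[Mg]Cc1c(OCOC)cccc1OCOC
F5 | step 6 | (2E)-1-[3-[(3R)-3-(tert-butyldimethylsilyloxy)-3,7-dimethyloct-6-en-1-yl]-2,4-bis(methoxymethoxy)phenyl]-3-[4-(methoxymethoxy)phenyl]prop-2-en-1-one | CC(C)=CCC[C@@](C)(O[Si](C)(C)C(C)(C)C)CCc1c(OCOC)ccc(C(=O)/C=C/c2ccc(OCOC)cc2)c1OCOC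
F6 | step 6 | (2E)-1-[3-[(3R)-3-(tert-butyldimethylsilyloxy)-3,7-dimethyloct-6-en-1-yl]-2,4-dihydroxyphenyl]-3-(4-hydroxyphenyl)prop-2-en-1-one | CC(C)=CCC[C@@](C)(O[Si](C)(C)C(C)(C)C)CCc1c(O)ccc(C(=O)/C=C/c2ccc(O)cc2)c1O
F7 | step 5 | 1-[3-[(3R)-3-hydroxy-3,7-dimethyloct-6-en-1-yl]-2,4-bis(methoxymethoxy)phenyl]ethan-1-one | CC(C)=CCC[C@@](C)(O)CCc1c(OCOC)ccc(C(C)=O)c1OCOC
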